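**Retrosynthetic overview**

1. Target 29 ⇒ chromanol 21: the (2Z,6E)-dienoate arm is grown last from the prenyl terminus (E-selective allylic oxidation, two-carbon ester homologation, Still–Gennari olefination).
2. 21 ⇒ diazo ketone 16. The strategy rests on the resorcinol-type benzene ring C4a–C5–C6–C7–C8–C8a (CH3 on C5, OH on C7, ether O1 on C8a) fused to the pyran ring O1–C2–C3–C4–C4a–C8a. It is cut into a vinylketene (C7, C4a, C5, C6) and an ethynyl ether (C8, C8a) whose oxygen is already O1 on stereocentre C2; the bonds formed are C7–C8, C4a–C8a and C6–C7.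
3. Ring order: the pyran ring closes first ([2+2] step) and the benzene ring second (4π opening, 6π closure, enolisation), both in step 10.
4. 16 ⇒ (R)-linalool 1 (C2 with its C–O bond, C3, C4, prenyl arm), trichloroethylene 2 (C8, C8a), tert-butyl acetate 7 (C4a, C7) and isopropenylmagnesium bromide 10 (C5, C6, 5-CH3). The ethynyl ether is carried as a robust dichlorovinyl ether and unveiled only two steps before the diazo ketone.

Key step: step 10

Assumption: (R)-(−)-linalool is taken as commercially available in high enantiomeric purity; along the route its descriptor switches between R and S only because CIP priorities change, the spatial arrangement at that carbon being kept throughout.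

**Route**

Step 1
Reactants: 1 (R)-linalool; 2 trichloroethylene
Product: 3 (3R)-3-{[(E)-1,2-dichloroethenyl]oxy}-3,7-dimethylocta-1,6-diene
Conditions: KH, THF, 0 °C; then Cl2C=CHCl, −40 °C → rt; used without delay
Reagents that add atoms: none
Why: The potassium alkoxide adds to dichloroacetylene formed in situ from trichloroethylene (alkoxide/trichloroethylene route to 1,2-dichlorovinyl ethers), which works for tertiary alkoxides and leaves the C–O bond of the stereocentre untouched; the product is kept at or below room temperature so that the allyl vinyl ether cannot undergo a Claisen shift.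

Step 2
Reactants: 3 (3R)-3-{[(E)-1,2-dichloroethenyl]oxy}-3,7-dimethylocta-1,6-diene
Product: 5 (3R)-3-{[(E)-1,2-dichloroethenyl]oxy}-3,7-dimethyloct-6-en-1-ol, via B-alkyl-9-BBN adduct 4 (not isolated)
Conditions: 9-BBN, THF, 0 °C → rt; then NaOH, H2O2, H2O, 0 °C
Reagents that add atoms: hydrogen peroxide, OO; 9-borabicyclo[3.3.1]nonane, B1C2CCCC1CCC2 (atoms kept only in 4)
Why: Anti-Markovnikov hydroboration–oxidation with 9-BBN is selective for the monosubstituted vinyl group over the trisubstituted alkene and the electron-poor dichlorovinyl ether, and it removes the allyl ether pattern so that no [3,3] shift can occur once the alkyne is made.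

Step 3
Reactants: 5 (3R)-3-{[(E)-1,2-dichloroethenyl]oxy}-3,7-dimethyloct-6-en-1-ol
Product: 6 (6R)-6-{[(E)-1,2-dichloroethenyl]oxy}-8-iodo-2,6-dimethyloct-2-ene
Conditions: I2, PPh3, imidazole, CH2Cl2, 0 °C
Reagents that add atoms: iodine, II
Why: Appel-type iodination of the primary alcohol proceeds under near-neutral conditions that the dichlorovinyl ether and the alkene tolerate.

Step 4
Reactants: 6 (6R)-6-{[(E)-1,2-dichloroethenyl]oxy}-8-iodo-2,6-dimethyloct-2-ene; 7 tert-butyl acetate
Product: 8 tert-butyl (5S)-5-{[(E)-1,2-dichloroethenyl]oxy}-5,9-dimethyldec-8-enoate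
Conditions: LiN(iPr)2, 7 (slight excess over base), THF, −78 °C; then 6, DMPU, −78 → −20 °C
Reagents that add atoms: none
Why: SN2 alkylation of the lithium enolate of tert-butyl acetate with an unhindered primary iodide forms C4–C4a, and keeping the ester in slight excess leaves no free amide base to dehydrochlorinate the dichlorovinyl ether.

Step 5
Reactants: 8 tert-butyl (5S)-5-{[(E)-1,2-dichloroethenyl]oxy}-5,9-dimethyldec-8-enoate
Product: 9 (5S)-5-{[(E)-1,2-dichloroethenyl]oxy}-5,9-dimethyldec-8-enal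
Conditions: iBu2AlH (1.1 equiv), toluene, −78 °C; aq KNaC4H4O6 work-up
Reagents that add atoms: none
Why: Partial reduction of the hindered tert-butyl ester stops at the tetrahedral aluminium alkoxide at −78 °C and releases the aldehyde on work-up.

Step 6
Reactants: 9 (5S)-5-{[(E)-1,2-dichloroethenyl]oxy}-5,9-dimethyldec-8-enal; 10 isopropenylmagnesium bromide
Product: 11 (7S)-7-{[(E)-1,2-dichloroethenyl]oxy}-2,7,11-trimethyldodeca-1,10-dien-3-ol (both C3 epimers)
Conditions: CH2=C(CH3)MgBr, THF, −78 → 0 °C; aq NH4Cl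
Reagents that add atoms: none
Why: Grignard 1,2-addition installs C5, C6 and the 5-methyl group and holds C7 at the alcohol level, which can pass through the butyllithium step that a ketone could not; the carbinol configuration is irrelevant because it is oxidised in step 8.

Step 7
Reactants: 11 (7S)-7-{[(E)-1,2-dichloroethenyl]oxy}-2,7,11-trimethyldodeca-1,10-dien-3-ol
Product: 13 (7S)-7-(ethynyloxy)-2,7,11-trimethyldodeca-1,10-dien-3-ol, via dilithio alkynyl ether alkoxide 12 (not isolated)
Conditions: n-BuLi (3.3 equiv), THF, −78 → −40 °C; MeOH, −78 °C; pH 7 work-up, Et3N-deactivated silica, ≤ 20 °C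
Reagents that add atoms: none
Why: After deprotonation of the hydroxyl, butyllithium eliminates HCl from the dichlorovinyl ether and exchanges the remaining chlorine for lithium (the standard dichlorovinyl ether to ynol ether conversion), and protonation at low temperature gives the terminal ethynyl ether.

Step 8
Reactants: 13 (7S)-7-(ethynyloxy)-2,7,11-trimethyldodeca-1,10-dien-3-ol
Product: 14 (7S)-7-(ethynyloxy)-2,7,11-trimethyldodeca-1,10-dien-3-one
Conditions: SO3·pyridine, DMSO, iPr2NEt, CH2Cl2, 0 °C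
Reagents that add atoms: none
Why: Parikh–Doering oxidation of the allylic alcohol runs in a basic medium at 0 °C throughout, so the acid- and heat-sensitive ethynyl ether is never exposed to a proton source or to warming.

Step 9
Reactants: 14 (7S)-7-(ethynyloxy)-2,7,11-trimethyldodeca-1,10-dien-3-one
Product: 16 (7R)-4-diazo-7-(ethynyloxy)-2,7,11-trimethyldodeca-1,10-dien-3-one, via trifluoroacetyl ketone lithium enolate 15 (not isolated)
Conditions: LiN(SiMe3)2 (1.1 equiv), THF, −78 °C; CF3CO2CH2CF3; solvent exchange without acidic wash; MsN3 (1.1 equiv), Et3N, H2O, MeCN, 0 → 20 °C; product kept cold and dark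
Reagents that add atoms: methanesulfonyl azide, CS(=O)(=O)N=[N+]=[N-]; 2,2,2-trifluoroethyl trifluoroacetate, O=C(OCC(F)(F)F)C(F)(F)F (atoms kept only in 15)
Why: Kinetic enolisation at the α′-methylene, C-trifluoroacetylation and transfer of N2 from the sulfonyl azide with loss of the trifluoroacetyl group (detrifluoroacetylative diazo transfer) is the standard route to α′-diazo enones; the ketone is far more acidic than the acetylenic C–H, so one equivalent of base leaves the alkyne untouched.

Step 10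
Reactants: 16 (7R)-4-diazo-7-(ethynyloxy)-2,7,11-trimethyldodeca-1,10-dien-3-one
Product: 21 (2R)-2,5-dimethyl-2-(4-methylpent-3-en-1-yl)-3,4-dihydro-2H-chromen-7-ol, via vinylketene 17 (not isolated), via fused cyclobutenone 18 (not isolated), via dienylketene 19 (not isolated), via cyclohexadienone 20 (not isolated)
Conditions: hν (254 nm, low-pressure Hg lamps, quartz), degassed ClCH2CH2Cl (0.01 M), 15–20 °C until N2 evolution ends; then 80 °C in the dark
Reagents that add atoms: none
Why: Proposed new method: light expels N2 and the isopropenyl group migrates (Wolff rearrangement) to give vinylketene 17, whose carbonyl carbon C7 is attacked by the nucleophilic terminal carbon C8 of the ethynyl ether while C8a bonds to C4a, giving the fused 3-alkoxycyclobutenone 18; 4π opening to dienylketene 19, 6π electrocyclisation (C6–C7) to dienone 20 and enolisation then give phenol 21. The closest known reactions are the Danheiser benzannulation in its photochemical Wolff form, where such vinylketenes combine with alkoxyacetylenes between two molecules, and intramolecular ketene [2+2] cycloadditions in which the tether joins the ketene α-carbon to the internal carbon of the π-bond; neither has been run with the alkoxyacetylene tethered through its oxygen or with a tertiary-alkyl ethynyl ether. The pyran ring closes in the [2+2] step through the C4a–C8a bond (6-exo-dig with respect to the alkyne, helped by the gem-disubstituted C2), and the benzene ring closes by 6π electrocyclisation of 19 followed by tautomerisation. No stereocentre of the product is made here: C4a of 18 forms as a mixture and becomes planar on ring opening, and C2 keeps the linalool configuration because its C–O bond is never broken. The step needs O1 on the ring carbon next to C4a, which both the polarisation of the ynol ether (C8 nucleophilic, C8a cation-stabilising) and the four-atom link O1–C2–C3–C4 dictate, and it needs the isopropenyl and ketenyl groups cis on C4a=C8a in 19, which the six-membered ring enforces. Generating the ketene with light at 15–20 °C stays below the temperature at which a tertiary ethynyl ether loses ketene by retro-ene fragmentation, and heat is applied only after that ether has been consumed.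

Step 11
Reactants: 21 (2R)-2,5-dimethyl-2-(4-methylpent-3-en-1-yl)-3,4-dihydro-2H-chromen-7-ol
Product: 22 {[(2R)-2,5-dimethyl-2-(4-methylpent-3-en-1-yl)-3,4-dihydro-2H-chromen-7-yl]oxy}tri(propan-2-yl)silane
Conditions: iPr3SiCl, imidazole, DMF, rt
Reagents that add atoms: chlorotri(propan-2-yl)silane, CC(C)[Si](Cl)(C(C)C)C(C)C
Why: Silylation masks the phenol as a bulky aryl silyl ether that should withstand the oxidant, the enolate, the hydride and the phosphonate anion used next.

Step 12
Reactants: 22 {[(2R)-2,5-dimethyl-2-(4-methylpent-3-en-1-yl)-3,4-dihydro-2H-chromen-7-yl]oxy}tri(propan-2-yl)silane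
Product: 23 (2E)-5-[(2R)-2,5-dimethyl-7-{[tri(propan-2-yl)silyl]oxy}-3,4-dihydro-2H-chromen-2-yl]-2-methylpent-2-en-1-ol
Conditions: SeO2 (cat.), t-BuOOH, salicylic acid (cat.), CH2Cl2, 0 °C → rt, stopped before full conversion
Reagents that add atoms: tert-butyl hydroperoxide, CC(C)(C)OO; selenium dioxide, O=[Se]=O
Why: The ene reaction and [2,3]-sigmatropic shift of the SeO2 allylic oxidation hydroxylate the methyl group trans to the chain of the only trisubstituted alkene, which sets the 6E geometry of the target.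

Step 13
Reactants: 23 (2E)-5-[(2R)-2,5-dimethyl-7-{[tri(propan-2-yl)silyl]oxy}-3,4-dihydro-2H-chromen-2-yl]-2-methylpent-2-en-1-ol
Product: 24 {[(2R)-2-[(3E)-5-bromo-4-methylpent-3-en-1-yl]-2,5-dimethyl-3,4-dihydro-2H-chromen-7-yl]oxy}tri(propan-2-yl)silane
Conditions: CBr4, PPh3, CH2Cl2, 0 °C; used directly
Reagents that add atoms: tetrabromomethane, BrC(Br)(Br)Br
Why: Appel bromination converts the primary allylic alcohol into the bromide by SN2 displacement without allylic transposition or loss of alkene geometry.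

Step 14
Reactants: 24 {[(2R)-2-[(3E)-5-bromo-4-methylpent-3-en-1-yl]-2,5-dimethyl-3,4-dihydro-2H-chromen-7-yl]oxy}tri(propan-2-yl)silane; 7 tert-butyl acetate
Product: 25 tert-butyl (4E)-7-[(2R)-2,5-dimethyl-7-{[tri(propan-2-yl)silyl]oxy}-3,4-dihydro-2H-chromen-2-yl]-4-methylhept-4-enoate
Conditions: LiN(iPr)2, 7, THF, −78 °C; then 24, −78 → −40 °C
Reagents that add atoms: none
Why: The lithium enolate of tert-butyl acetate displaces the primary allylic bromide at the unsubstituted carbon (SN2 enolate alkylation), adding the two carbons between the two alkenes.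

Step 15
Reactants: 25 tert-butyl (4E)-7-[(2R)-2,5-dimethyl-7-{[tri(propan-2-yl)silyl]oxy}-3,4-dihydro-2H-chromen-2-yl]-4-methylhept-4-enoate
Product: 26 (4E)-7-[(2R)-2,5-dimethyl-7-{[tri(propan-2-yl)silyl]oxy}-3,4-dihydro-2H-chromen-2-yl]-4-methylhept-4-enal
Conditions: iBu2AlH (1.1 equiv), CH2Cl2, −78 °C; aq KNaC4H4O6 work-up
Reagents that add atoms: none
Why: Partial reduction of the tert-butyl ester at −78 °C gives the aldehyde, as in step 5.

Step 16
Reactants: 26 (4E)-7-[(2R)-2,5-dimethyl-7-{[tri(propan-2-yl)silyl]oxy}-3,4-dihydro-2H-chromen-2-yl]-4-methylhept-4-enal; 27 methyl 2-[bis(2,2,2-trifluoroethoxy)phosphoryl]propanoate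
Product: 28 methyl (2Z,6E)-9-[(2R)-2,5-dimethyl-7-{[tri(propan-2-yl)silyl]oxy}-3,4-dihydro-2H-chromen-2-yl]-2,6-dimethylnona-2,6-dienoate
Conditions: KN(SiMe3)2, 18-crown-6, THF, −78 °C; then 26
Reagents that add atoms: none
Why: In the Still–Gennari olefination the electron-poor bis(trifluoroethyl) phosphonate with a dissociated potassium counter-ion eliminates fast from the kinetic adduct, which should give the Z-configured 2-methyl enoate with an aliphatic aldehyde.

Step 17
Reactants: 28 methyl (2Z,6E)-9-[(2R)-2,5-dimethyl-7-{[tri(propan-2-yl)silyl]oxy}-3,4-dihydro-2H-chromen-2-yl]-2,6-dimethylnona-2,6-dienoate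
Product: 29 methyl (2Z,6E)-9-[(2R)-7-hydroxy-2,5-dimethyl-3,4-dihydro-2H-chromen-2-yl]-2,6-dimethylnona-2,6-dienoate
Conditions: Bu4NF, AcOH, THF, 0 °C
Reagents that add atoms: none
Why: Fluoride cleaves the aryl silyl ether quickly at 0 °C, and the acetic acid buffer keeps the phenoxide from isomerising or hydrolysing the Z-enoate.

**Compound list**

1 | (R)-linalool | CC(C)=CCC[C@](O)(C)C=C | starting material
2 | trichloroethylene | ClC=C(Cl)Cl | starting material
3 | (3R)-3-{[(E)-1,2-dichloroethenyl]oxy}-3,7-dimethylocta-1,6-diene | CC(C)=CCC[C@](O/C(Cl)=C\Cl)(C)C=C | intermediate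
4 | 9-[(3S)-3-{[(E)-1,2-dichloroethenyl]oxy}-3,7-dimethyloct-6-en-1-yl]-9-borabicyclo[3.3.1]nonane (not isolated) | CC(C)=CCC[C@](O/C(Cl)=C\Cl)(C)CCB1C2CCCC1CCC2 | intermediate
5 | (3R)-3-{[(E)-1,2-dichloroethenyl]oxy}-3,7-dimethyloct-6-en-1-ol | CC(C)=CCC[C@](O/C(Cl)=C\Cl)(C)CCO | intermediate
6 | (6R)-6-{[(E)-1,2-dichloroethenyl]oxy}-8-iodo-2,6-dimethyloct-2-ene | CC(C)=CCC[C@](O/C(Cl)=C\Cl)(C)CCI | intermediate
7 | tert-butyl acetate | CC(=O)OC(C)(C)C | starting material
8 | tert-butyl (5S)-5-{[(E)-1,2-dichloroethenyl]oxy}-5,9-dimethyldec-8-enoate | CC(C)=CCC[C@](O/C(Cl)=C\Cl)(C)CCCC(=O)OC(C)(C)C | intermediate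
9 | (5S)-5-{[(E)-1,2-dichloroethenyl]oxy}-5,9-dimethyldec-8-enal | CC(C)=CCC[C@](O/C(Cl)=C\Cl)(C)CCCC=O | intermediate
10 | isopropenylmagnesium bromide | CC(=C)[Mg]Br | starting material
11 | (7S)-7-{[(E)-1,2-dichloroethenyl]oxy}-2,7,11-trimethyldodeca-1,10-dien-3-ol (both C3 epimers) | CC(C)=CCC[C@](O/C(Cl)=C\Cl)(C)CCCC(O)C(C)=C | intermediate
12 | dilithio derivative of 13 (lithium acetylide and lithium alkoxide; not isolated) | CC(C)=CCC[C@](OC#C[Li])(C)CCCC(O[Li])C(C)=C | intermediate
13 | (7S)-7-(ethynyloxy)-2,7,11-trimethyldodeca-1,10-dien-3-ol (both C3 epimers) | CC(C)=CCC[C@](OC#C)(C)CCCC(O)C(C)=C | intermediate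
14 | (7S)-7-(ethynyloxy)-2,7,11-trimethyldodeca-1,10-dien-3-one | CC(C)=CCC[C@](OC#C)(C)CCCC(=O)C(C)=C | intermediate
15 | (7R)-7-(ethynyloxy)-2,7,11-trimethyl-4-(trifluoroacetyl)dodeca-1,10-dien-3-one, present as its lithium enolate (not isolated) | CC(C)=CCC[C@](OC#C)(C)CCC(C(=O)C(F)(F)F)C(=O)C(C)=C | intermediate
16 | (7R)-4-diazo-7-(ethynyloxy)-2,7,11-trimethyldodeca-1,10-dien-3-one | CC(C)=CCC[C@](OC#C)(C)CCC(=[N+]=[N-])C(=O)C(C)=C | intermediate
17 | (5R)-5-(ethynyloxy)-5,9-dimethyl-2-(prop-1-en-2-yl)deca-1,8-dien-1-one (vinylketene; not isolated) | CC(C)=CCC[C@](OC#C)(C)CCC(=C=O)C(C)=C | intermediate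
18 | (3R)-3-methyl-3-(4-methylpent-3-en-1-yl)-6-(prop-1-en-2-yl)-2-oxabicyclo[4.2.0]oct-1(8)-en-7-one (both C6 epimers; not isolated) | CC(C)=CCC[C@]1(C)CCC2(C(C)=C)C(=O)C=C2O1 | intermediate
19 | 2-[(2R)-2-methyl-2-(4-methylpent-3-en-1-yl)-5-(prop-1-en-2-yl)-3,4-dihydro-2H-pyran-6-yl]ethen-1-one (dienylketene; not isolated) | CC(C)=CCC[C@]1(C)CCC(C(C)=C)=C(C=C=O)O1 | intermediate
20 | (2R)-2,5-dimethyl-2-(4-methylpent-3-en-1-yl)-3,4-dihydro-2H-chromen-7(6H)-one (not isolated) | CC(C)=CCC[C@]1(C)CCC2=C(C)CC(=O)C=C2O1 | intermediate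
21 | (2R)-2,5-dimethyl-2-(4-methylpent-3-en-1-yl)-3,4-dihydro-2H-chromen-7-ol | CC(C)=CCC[C@]1(C)CCc2c(C)cc(O)cc2O1 | intermediate
22 | {[(2R)-2,5-dimethyl-2-(4-methylpent-3-en-1-yl)-3,4-dihydro-2H-chromen-7-yl]oxy}tri(propan-2-yl)silane | CC(C)=CCC[C@]1(C)CCc2c(C)cc(O[Si](C(C)C)(C(C)C)C(C)C)cc2O1 | intermediate
23 | (2E)-5-[(2R)-2,5-dimethyl-7-{[tri(propan-2-yl)silyl]oxy}-3,4-dihydro-2H-chromen-2-yl]-2-methylpent-2-en-1-ol | OC/C(C)=C/CC[C@]1(C)CCc2c(C)cc(O[Si](C(C)C)(C(C)C)C(C)C)cc2O1 | intermediate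
24 | {[(2R)-2-[(3E)-5-bromo-4-methylpent-3-en-1-yl]-2,5-dimethyl-3,4-dihydro-2H-chromen-7-yl]oxy}tri(propan-2-yl)silane | BrC/C(C)=C/CC[C@]1(C)CCc2c(C)cc(O[Si](C(C)C)(C(C)C)C(C)C)cc2O1 | intermediate
25 | tert-butyl (4E)-7-[(2R)-2,5-dimethyl-7-{[tri(propan-2-yl)silyl]oxy}-3,4-dihydro-2H-chromen-2-yl]-4-methylhept-4-enoate | CC(C)(C)OC(=O)CC/C(C)=C/CC[C@]1(C)CCc2c(C)cc(O[Si](C(C)C)(C(C)C)C(C)C)cc2O1 | intermediate
26 | (4E)-7-[(2R)-2,5-dimethyl-7-{[tri(propan-2-yl)silyl]oxy}-3,4-dihydro-2H-chromen-2-yl]-4-methylhept-4-enal | O=CCC/C(C)=C/CC[C@]1(C)CCc2c(C)cc(O[Si](C(C)C)(C(C)C)C(C)C)cc2O1 | intermediate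
27 | methyl 2-[bis(2,2,2-trifluoroethoxy)phosphoryl]propanoate | COC(=O)C(C)P(=O)(OCC(F)(F)F)OCC(F)(F)F | starting material
28 | methyl (2Z,6E)-9-[(2R)-2,5-dimethyl-7-{[tri(propan-2-yl)silyl]oxy}-3,4-dihydro-2H-chromen-2-yl]-2,6-dimethylnona-2,6-dienoate | COC(=O)/C(C)=C\CC/C(C)=C/CC[C@]1(C)CCc2c(C)cc(O[Si](C(C)C)(C(C)C)C(C)C)cc2O1 | intermediate
29 | methyl (2Z,6E)-9-[(2R)-7-hydroxy-2,5-dimethyl-3,4-dihydro-2H-chromen-2-yl]-2,6-dimethylnona-2,6-dienoate (CNP0319148.1) | COC(=O)/C(C)=C\CC/C(C)=C/CC[C@]1(C)CCc2c(C)cc(O)cc2O1 | target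

**Step count**

Total: 17 steps. Longest linear sequence: 17 steps, from (R)-linalool 1 to 29.

**Steps most likely to fail**

Step 10 (key step, proposed new method). Capture of the photogenerated vinylketene by the tethered alkyne may be outrun by ketene dimerisation, by a 1,2-hydride shift at the carbene stage, or by retro-ene fragmentation of the tertiary ethynyl ether before it is consumed. The fallback uses known chemistry and brings the arene in ready-made; it sets out from 1 and returns to the route at 22. Commercial 3-bromo-5-methylphenol is iodinated para to the hydroxyl (N-iodosuccinimide, cat. TsOH, MeCN) to give 3-bromo-4-iodo-5-methylphenol F1, which is silylated (iPr3SiCl, imidazole, DMF) to (3-bromo-4-iodo-5-methylphenoxy)tri(propan-2-yl)silane F2. (R)-Linalool 1 is hydroborated at its vinyl group with 9-BBN to 9-[(3S)-3-hydroxy-3,7-dimethyloct-6-en-1-yl]-9-borabicyclo[3.3.1]nonane F3. F3 is coupled in the same flask with F2 at the C–I bond (B-alkyl Suzuki–Miyaura coupling; PdCl2(dppf), K3PO4, THF/DMF/H2O, rt → 50 °C) to give (3R)-1-(2-bromo-6-methyl-4-{[tri(propan-2-yl)silyl]oxy}phenyl)-3,7-dimethyloct-6-en-3-ol F4. Palladium-catalysed intramolecular aryl ether formation between the tertiary alcohol and the aryl bromide (Pd(OAc)2, 2-(di-tert-butylphosphino)-1,1′-binaphthyl, Cs2CO3, toluene, 80 °C) then closes the pyran ring without touching the carbinol C–O bond and gives 22.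

Step 9. The sulfonyl azide may add as a 1,3-dipole to the electron-rich ethynyl ether, or the alkyne may be hydrated while the acidic trifluoroacetyl intermediate is handled, faster than N2 is transferred to the ketone. The fallback caps the alkyne terminus with silicon through the azide step; it sets out from 11 and returns at 16. Dilithio species 12, generated as in step 7, is quenched with Me3SiCl in place of methanol to give trimethyl({(7S)-2,7,11-trimethyl-7-{[(trimethylsilyl)ethynyl]oxy}dodeca-1,10-dien-3-yl}oxy)silane F5. Brief K2CO3/MeOH at −20 °C frees only the alcohol and gives (7S)-2,7,11-trimethyl-7-{[(trimethylsilyl)ethynyl]oxy}dodeca-1,10-dien-3-ol F6. Parikh–Doering oxidation as in step 8 gives (7S)-2,7,11-trimethyl-7-{[(trimethylsilyl)ethynyl]oxy}dodeca-1,10-dien-3-one F7. Trifluoroacetylation as in step 9 gives (7R)-2,7,11-trimethyl-4-(trifluoroacetyl)-7-{[(trimethylsilyl)ethynyl]oxy}dodeca-1,10-dien-3-one F8 as its lithium enolate, and diazo transfer to it gives (7R)-4-diazo-2,7,11-trimethyl-7-{[(trimethylsilyl)ethynyl]oxy}dodeca-1,10-dien-3-one F9, whose alkyne is shielded from the azide. Bu4NF (THF, −20 °C) then removes the silyl cap and gives 16.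

Step 12. The allylic oxidation may run on to the enal, stall at low conversion, or attack the benzylic C4 and aryl methyl positions of the electron-rich chroman. The fallback rebuilds the E-trisubstituted allylic alcohol by olefination instead of C–H oxidation; it sets out from 22 and returns at 23. Dihydroxylation of the only alkene (K2OsO2(OH)4 cat., N-methylmorpholine N-oxide, acetone/H2O) gives 5-[(2S)-2,5-dimethyl-7-{[tri(propan-2-yl)silyl]oxy}-3,4-dihydro-2H-chromen-2-yl]-2-methylpentane-2,3-diol F10. NaIO4 (THF/H2O) cleaves it to 3-[(2S)-2,5-dimethyl-7-{[tri(propan-2-yl)silyl]oxy}-3,4-dihydro-2H-chromen-2-yl]propanal F11. Wittig reaction with the stabilised ylide ethyl 2-(triphenylphosphoranylidene)propanoate (toluene, 80 °C; E-selective) gives ethyl (2E)-5-[(2R)-2,5-dimethyl-7-{[tri(propan-2-yl)silyl]oxy}-3,4-dihydro-2H-chromen-2-yl]-2-methylpent-2-enoate F12, and iBu2AlH (CH2Cl2, −78 °C) reduces the ester to 23.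

**Further compounds**

F1 | step 10 | 3-bromo-4-iodo-5-methylphenol | Cc1cc(O)cc(Br)c1I
F2 | step 10 | (3-bromo-4-iodo-5-methylphenoxy)tri(propan-2-yl)silane | Cc1cc(O[Si](C(C)C)(C(C)C)C(C)C)cc(Br)c1I
F3 | step 10 | 9-[(3S)-3-hydroxy-3,7-dimethyloct-6-en-1-yl]-9-borabicyclo[3.3.1]nonane | CC(C)=CCC[C@](O)(C)CCB1C2CCCC1CCC2
F4 | step 10 | (3R)-1-(2-bromo-6-methyl-4-{[tri(propan-2-yl)silyl]oxy}phenyl)-3,7-dimethyloct-6-en-3-ol | CC(C)=CCC[C@](O)(C)CCc1c(C)cc(O[Si](C(C)C)(C(C)C)C(C)C)cc1Br
F5 | step 9 | trimethyl({(7S)-2,7,11-trimethyl-7-{[(trimethylsilyl)ethynyl]oxy}dodeca-1,10-dien-3-yl}oxy)silane | CC(C)=CCC[C@](OC#C[Si](C)(C)C)(C)CCCC(O[Si](C)(C)C)C(C)=C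
F6 | step 9 | (7S)-2,7,11-trimethyl-7-{[(trimethylsilyl)ethynyl]oxy}dodeca-1,10-dien-3-ol | CC(C)=CCC[C@](OC#C[Si](C)(C)C)(C)CCCC(O)C(C)=C
F7 | step 9 | (7S)-2,7,11-trimethyl-7-{[(trimethylsilyl)ethynyl]oxy}dodeca-1,10-dien-3-one | CC(C)=CCC[C@](OC#C[Si](C)(C)C)(C)CCCC(=O)C(C)=C
F8 | step 9 | (7R)-2,7,11-trimethyl-4-(trifluoroacetyl)-7-{[(trimethylsilyl)ethynyl]oxy}dodeca-1,10-dien-3-one (as lithium enolate) | CC(C)=CCC[C@](OC#C[Si](C)(C)C)(C)CCC(C(=O)C(F)(F)F)C(=O)C(C)=C
F9 | step 9 | (7R)-4-diazo-2,7,11-trimethyl-7-{[(trimethylsilyl)ethynyl]oxy}dodeca-1,10-dien-3-one | CC(C)=CCC[C@](OC#C[Si](C)(C)C)(C)CCC(=[N+]=[N-])C(=O)C(C)=C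
F10 | step 12 | 5-[(2S)-2,5-dimethyl-7-{[tri(propan-2-yl)silyl]oxy}-3,4-dihydro-2H-chromen-2-yl]-2-methylpentane-2,3-diol | CC(C)(O)C(O)CC[C@]1(C)CCc2c(C)cc(O[Si](C(C)C)(C(C)C)C(C)C)cc2O1
F11 | step 12 | 3-[(2S)-2,5-dimethyl-7-{[tri(propan-2-yl)silyl]oxy}-3,4-dihydro-2H-chromen-2-yl]propanal | O=CCC[C@]1(C)CCc2c(C)cc(O[Si](C(C)C)(C(C)C)C(C)C)cc2O1
F12 | step 12 | ethyl (2E)-5-[(2R)-2,5-dimethyl-7-{[tri(propan-2-yl)silyl]oxy}-3,4-dihydro-2H-chromen-2-yl]-2-methylpent-2-enoate | CCOC(=O)/C(C)=C/CC[C@]1(C)CCc2c(C)cc(O[Si](C(C)C)(C(C)C)C(C)C)cc2O1
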